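The constants of this flask are not given, and the reckoning below takes as its chosen shortcut a span read from the readings of the earlier runs, a span that differs from run to run.

| flask | Q | G | L | time |
|---|---|---|---|---|
| east | 200 mM | 400 mM | 20.0 mM |  |
| north | 120 mM | 320 mM | 20.0 mM |  |
| south-west | 200 mM | 400 mM | 40.0 mM |  |
| south | 50.0 mM | 100 mM | 20.0 mM | 26 min |

| east run: time / min | east run: [E] / mM | north run: time / min | north run: [E] / mM | south-west run: time / min | south-west run: [E] / mM |
|---|---|---|---|---|---|
| 5.2 | 77.8 | 5.2 | 50.6 | 5.2 | 119.4 |
| 10 | 120.5 | 10 | 75.0 | 10 | 161.1 |
| 16 | 149.0 | 16 | 93.4 | 16 | 180.5 |
| 21 | 162.8 | 21 | 101.2 | 21 | 189.1 |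
| 26 | 172.8 | 26 | 107.0 | 26 | 193.4 |

(readings scatter by 0.6 mM)

* how the opening rate goes with [L] round the charge of the east run: the exponent of the rate at two percent of Q gone to E
* the north run starts with 80.0 mM less of Q and of G than the east run, and with no E. Compared where both hold the same amount of Q, once fifteen percent of what the north run was charged with has turned into E, is the north run faster, slower or alike (within a tenth)?
* E in the south run at 26 min, as a share of the Q charged

- Overall: Q + G -> E, with L as catalyst.
- Constant volume, constant temperature.
- Readings of a species count what is bound in complexes too.
- "The second partner" is G.
- An order is taken over about fifteen percent of the charge, up and down.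

1. Take [Q] as charge minus E and [G] likewise. A rate k[Q][G] would then make ln([G]/[Q]) climb in a straight line with time. In the east run the readings at 26 min give 140 mM for the span W, which is the excess of [G] over [Q] divided by the climb of ln([G]/[Q]) from the charge to that time; a smaller span means a faster flask.

2. The north run gives 110 mM, less than the east run, so the span shrinks as the charge shrinks. Both runs keep the same excess of 200 mM, so at equal Q they hold equal G, and the ratio of spans, 1.27, reads the north run as the faster.

3. The south-west run gives 72.7 mM, and against the east run that is an exponent in [L] of 0.944, a reading over the whole run and not at the opening.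

4. The bracket for the south run comes next. A rate following [Q] by itself would repeat the east share, 86.4%, which is the ceiling. The east span carried over unchanged gives 46.2%, which is the floor.

5. Tightening is my own judgement. The south charge lies below the north charge, so the north span raises the floor to 53.5%. Continuing the shrinkage as a power of the Q charge, with exponent 0.468, gives a span of 73.1 mM and lowers the ceiling to 66.2%.

6. The forecast gives 0.9, faster and 72%, the last with the words “This is poorly determined”. That share lies above the tightened ceiling, though below the first one.

The flask gives 0.98, faster and 56.3%, the last lying above the raised floor and below the lowered ceiling.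

    L + Q ⇌ LQ, settled at all times (1.170 M⁻¹)
    LQ + G ⇌ LQG, settled at all times (13.00 M⁻¹)
    LQG → E + L (5.538 min⁻¹)
    2 Q ⇌ Q2, settled at all times (47.80 M⁻¹)
    2 L → 2 Wa (2.016 M⁻¹ min⁻¹)

The south result corresponds to a span of 101 mM, below the north run's. E in the south run comes to 56.3% at 26 min because of the joining of 2 Q to Q2 acting together with the loss of 2 L to 2 Wa. Without the joining the south run reaches 81.0%, and without the loss of L it reaches 77.7%.

All runs are calculated with made-up constants, noise included.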